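**Retrosynthetic overview**

1. The all-E C40 target has two identical (3S,4S)-3,4-dihydroxy rings (ring A = ring B, C2 symmetry). It is cut at C11=C12 and C11'=C12' into two C15 tributylphosphonium salts and the C10 dialdehyde (double Wittig).
2. Each C15 unit comes from a ring enol triflate (C6–OTf) and (E)-3-methylpent-2-en-4-yn-1-ol by Sonogashira coupling at C6–C7; the 9E geometry is bought with the enynol.
3. The only ring-forming event is closure of C2–C3: a zinc homoenolate carbon (C2) adds 6-exo to the C3 aldehyde of an acyclic iodo keto aldehyde. The homoenolate rests as a strained zinc cyclopropoxide (temporary three-membered ring C6–C1–C2), whose opening drives the closure and whose C6 epimers converge.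
4. Enabling feature: in each ring C2 is joined to C6 (the ring carbon that carries the C7≡C8 alkyne, a ketone in the precursor) through the quaternary C1 (gem-dimethyl). C2 is therefore the β-carbon of a ketone homoenolate that can neither enolize nor lose a β-hydride, and the axial C1 methyl steers the chair.
5. The acyclic precursor is assembled from methyl isobutyrate (C1 and its methyls), CH2I2 (C2), EtMgBr (C5 and its methyl) and crotonaldehyde (C3, C4) by a syn-selective boron aldol that sets C4; C5 is a relay stereocentre erased at the triflate stage.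

Key step: step 7

Assumption: (−)-Ipc2BOTf, the reagent derived from (+)-α-pinene, is taken to deliver the Z-enol borinate to the Si face of the aldehyde (the sense of the related allylboration); if the sense proves opposite, the (+)-reagent is used and nothing else changes.
Remark: locants C1–C15 in the explanations are carotenoid locants (ring C1–C6, chain C7–C15, primes for the second half).

**Route**

Step 1
Reactants: 1 methyl isobutyrate
Product: 3 methyl 3-iodo-2,2-dimethylpropanoate, via lithium ester enolate 2 (not isolated)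
Conditions: LiN(iPr)2, THF, −78 °C; CH2I2 (excess), −78 → 25 °C
Reagents that add atoms: diiodomethane ICI
Why: Alkylation (SN2) of the fully substituted ester enolate with diiodomethane should stop at the mono-adduct because the neopentyl iodide formed is inert to a second displacement; no stereocentre is formed.

Step 2
Reactants: 3 methyl 3-iodo-2,2-dimethylpropanoate
Product: 4 3-iodo-N-methoxy-N,2,2-trimethylpropanamide
Conditions: MeNHOMe·HCl, iPrMgCl, THF, −20 → 0 °C
Reagents that add atoms: N,O-dimethylhydroxylamine hydrochloride CNOC.Cl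
Why: Weinreb amide formation by aminolysis of the ester with the magnesium amide should be clean because the ester has no α-hydrogen and the neopentyl C–I bond does not react with the amide or with iPrMgCl at this temperature.

Step 3
Reactants: 4 3-iodo-N-methoxy-N,2,2-trimethylpropanamide
Product: 6 1-iodo-2,2-dimethylpentan-3-one, via magnesium hemiaminal alkoxide 5 (not isolated)
Conditions: EtMgBr, THF, 0 °C; aq NH4Cl
Reagents that add atoms: ethylmagnesium bromide CC[Mg]Br
Why: Weinreb ketone synthesis, in which the chelated tetrahedral adduct resists a second addition and releases the ethyl ketone on work-up, the neopentyl iodide being too hindered for substitution or exchange at 0 °C.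

Step 4
Reactants: 6 1-iodo-2,2-dimethylpentan-3-one; 7 (E)-but-2-enal
Product: 10 (4S,5R,6E)-5-hydroxy-1-iodo-2,2,4-trimethyloct-6-en-3-one, via Z-enol diisopinocampheylborinate 8 (not isolated), via boron aldolate 9 (not isolated)
Conditions: (−)-Ipc2BOTf, iPr2NEt, CH2Cl2, −78 °C; 7, −78 → −20 °C; H2O2, MeOH, pH 7 buffer, 0 °C
Reagents that add atoms: none
Why: Diisopinocampheylboron-mediated aldol reaction, in which 6 can enolize only towards its ethyl group (the other α-carbon, C1, is quaternary), the Z-enol borinate reacts through a chair to give the syn relation between the C4 oxygen and the C5 methyl, and the isopinocampheyl ligands choose the aldehyde face and so set C4 (see the assumption).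

Step 5
Reactants: 10 (4S,5R,6E)-5-hydroxy-1-iodo-2,2,4-trimethyloct-6-en-3-one
Product: 11 (4S,5R,6E)-5-(tert-butyldimethylsilyloxy)-1-iodo-2,2,4-trimethyloct-6-en-3-one
Conditions: tBuMe2SiOTf, 2,6-lutidine, CH2Cl2, −78 → 0 °C
Reagents that add atoms: tert-butyldimethylsilyl triflate CC(C)(C)[Si](C)(C)OS(=O)(=O)C(F)(F)F
Why: Silylation of the secondary alcohol with a silyl triflate and a hindered pyridine base should leave the ketone, the alkene, the iodide and both stereocentres untouched.

Step 6
Reactants: 11 (4S,5R,6E)-5-(tert-butyldimethylsilyloxy)-1-iodo-2,2,4-trimethyloct-6-en-3-one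
Product: 13 (2S,3S)-2-(tert-butyldimethylsilyloxy)-6-iodo-3,5,5-trimethyl-4-oxohexanal, via secondary ozonide 12 (not isolated)
Conditions: O3, CH2Cl2, −78 °C (stopped at the first blue tinge); PPh3, −78 → 25 °C
Reagents that add atoms: ozone [O-][O+]=O
Why: Ozonolysis with reductive work-up cleaves the only alkene and unveils the C3 aldehyde under neutral conditions that should not epimerize C4 or touch the neopentyl iodide and the ketone.

Step 7
Reactants: 13 (2S,3S)-2-(tert-butyldimethylsilyloxy)-6-iodo-3,5,5-trimethyl-4-oxohexanal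
Product: 16 (4S,5S,6S)-5-(tert-butyldimethylsilyloxy)-4-hydroxy-2,2,6-trimethylcyclohexan-1-one, via open zinc homoenolate 14 (not isolated), via zinc cyclopropoxide 15 (not isolated)
Conditions: Zn dust (activated with BrCH2CH2Br and Me3SiCl), LiCl, THF, 25 °C; then DMSO, 45 °C; aq NH4Cl
Reagents that add atoms: none
Why: Proposed new method: zinc inserts into the neopentyl C2–I bond to give the β-zincio ketone 14, which should rest as the strained zinc cyclopropoxide 15 (reversible 3-exo addition to the C6 ketone, both C6 epimers) and be drained from it by irreversible addition of C2 to the C3 aldehyde, so that release of roughly 27 kcal/mol of cyclopropane strain drives formation of the C2–C3 bond. The closest known reactions are the additions of zinc and titanium ester homoenolates to aldehydes (homo-Reformatsky reaction) and the zinc-mediated ring-opening C–C bond formations of cyclopropanols. The six-membered ring closes in the 6-exo-trig mode through a chair in which the C5 methyl and the C4 silyloxy group are equatorial, the C4–O bond lying antiperiplanar to the forming bond and zinc being able to bridge O3 and O4. The new C3 stereocentre is controlled by the axial methyl on C1, which forbids an axial zinc-bound carbonyl oxygen (1,3-diaxial clash) and places O3 equatorial, trans to O4 (3S). The step needs chemoselectivity for the aldehyde over the ketone, secured because ketone addition is reversible and aldehyde addition is not, and regioselective reopening of 15 to the primary C–Zn bond, secured because polar ring opening puts zinc on the less substituted carbon. The quaternary C1 excludes β-hydride elimination and enolization of the homoenolate, and the gem-dialkyl effect favours closure.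

Step 8
Reactants: 16 (4S,5S,6S)-5-(tert-butyldimethylsilyloxy)-4-hydroxy-2,2,6-trimethylcyclohexan-1-one
Product: 17 (4S,5S,6S)-4,5-bis(tert-butyldimethylsilyloxy)-2,2,6-trimethylcyclohexan-1-one
Conditions: tBuMe2SiOTf, 2,6-lutidine, CH2Cl2, 0 °C
Reagents that add atoms: tert-butyldimethylsilyl triflate CC(C)(C)[Si](C)(C)OS(=O)(=O)C(F)(F)F
Why: Silylation of the C3 alcohol protects it against the base and the triflating agent of the next step and should not enolize the hindered ketone with this weak base.

Step 9
Reactants: 17 (4S,5S,6S)-4,5-bis(tert-butyldimethylsilyloxy)-2,2,6-trimethylcyclohexan-1-one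
Product: 19 (3S,4S)-3,4-bis(tert-butyldimethylsilyloxy)-2,6,6-trimethylcyclohex-1-en-1-yl trifluoromethanesulfonate, via potassium enolate 18 (not isolated)
Conditions: KN(SiMe3)2, THF, −78 °C; PhNTf2, −78 → 0 °C
Reagents that add atoms: N-phenylbis(trifluoromethanesulfonimide) O=S(=O)(N(c1ccccc1)S(=O)(=O)C(F)(F)F)C(F)(F)F
Why: Enol triflate formation, in which the ketone can be deprotonated only at C5 (C1 is quaternary), which erases the relay stereocentre, while the equatorial C4 silyloxy group lies near the enolate plane so that β-elimination is stereoelectronically disfavoured.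

Step 10
Reactants: 19 (3S,4S)-3,4-bis(tert-butyldimethylsilyloxy)-2,6,6-trimethylcyclohex-1-en-1-yl trifluoromethanesulfonate; 20 (2E)-3-methylpent-2-en-4-yn-1-ol
Product: 21 (2E)-5-[(3S,4S)-3,4-bis(tert-butyldimethylsilyloxy)-2,6,6-trimethylcyclohex-1-en-1-yl]-3-methylpent-2-en-4-yn-1-ol
Conditions: Pd(PPh3)4 (cat.), CuI (cat.), iPr2NH, DMF, 40 °C
Reagents that add atoms: none
Why: Sonogashira coupling of the hindered cyclohexenyl triflate with the terminal alkyne forms the C6–C7 bond and carries the E geometry of the enynol unchanged into the 9E double bond.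

Step 11
Reactants: 21 (2E)-5-[(3S,4S)-3,4-bis(tert-butyldimethylsilyloxy)-2,6,6-trimethylcyclohex-1-en-1-yl]-3-methylpent-2-en-4-yn-1-ol
Product: 22 (3S,4S)-1-[(3E)-5-bromo-3-methylpent-3-en-1-yn-1-yl]-3,4-bis(tert-butyldimethylsilyloxy)-2,6,6-trimethylcyclohex-1-ene
Conditions: CBr4, PPh3, CH2Cl2, −20 °C
Reagents that add atoms: tetrabromomethane BrC(Br)(Br)Br
Why: Appel bromination converts the primary allylic alcohol into the bromide under neutral conditions that spare the silyl ethers, the enyne and the ionizable allylic C4–O bond.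

Step 12
Reactants: 22 (3S,4S)-1-[(3E)-5-bromo-3-methylpent-3-en-1-yn-1-yl]-3,4-bis(tert-butyldimethylsilyloxy)-2,6,6-trimethylcyclohex-1-ene
Product: 23 tributyl{(2E)-5-[(3S,4S)-3,4-bis(tert-butyldimethylsilyloxy)-2,6,6-trimethylcyclohex-1-en-1-yl]-3-methylpent-2-en-4-yn-1-yl}phosphonium bromide
Conditions: PBu3, EtOAc, 25 °C
Reagents that add atoms: tributylphosphine CCCCP(CCCC)CCCC
Why: Quaternization (SN2) of the primary allylic bromide by the strongly nucleophilic trialkylphosphine should give the salt without allylic transposition.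

Step 13
Reactants: 23 tributyl{(2E)-5-[(3S,4S)-3,4-bis(tert-butyldimethylsilyloxy)-2,6,6-trimethylcyclohex-1-en-1-yl]-3-methylpent-2-en-4-yn-1-yl}phosphonium bromide (two equivalents); 24 (2E,4E,6E)-2,7-dimethylocta-2,4,6-trienedial
Product: 27 (all-E,3S,4S,3'S,4'S)-3,4,3',4'-tetrakis(tert-butyldimethylsilyloxy)-7,8,7',8'-tetradehydro-β,β-carotene, via phosphorus ylide 25 (not isolated), via C25 monoaldehyde 26 (not isolated)
Conditions: NaOMe, CH2Cl2/MeOH, 0 → 25 °C, dark
Reagents that add atoms: none
Why: Double Wittig olefination, in which allylic trialkylphosphonium ylides are known to favour E-alkenes and are less delocalized than triphenylphosphonium ylides, which should form the 11E and 11'E bonds and preserve 9E and 9'E, the remaining double bonds coming unchanged from 24.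

Step 14
Reactants: 27 (all-E,3S,4S,3'S,4'S)-3,4,3',4'-tetrakis(tert-butyldimethylsilyloxy)-7,8,7',8'-tetradehydro-β,β-carotene
Product: 28 (all-E,3S,4S,3'S,4'S)-7,8,7',8'-tetradehydro-β,β-carotene-3,4,3',4'-tetrol (CNP0283832.1)
Conditions: Bu4NF, AcOH, THF, 25 °C, dark, argon
Reagents that add atoms: none
Why: Fluoride-mediated desilylation buffered with acetic acid should free the four hydroxyl groups without the acid that would ionize the allylic C4 and C4' alcohols and without touching any stereocentre or double bond.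

**Compound list**

1 | methyl isobutyrate | COC(=O)C(C)C | starting material
2 | lithium enolate of methyl isobutyrate | COC(O[Li])=C(C)C | intermediate
3 | methyl 3-iodo-2,2-dimethylpropanoate | COC(=O)C(C)(C)CI | intermediate
4 | 3-iodo-N-methoxy-N,2,2-trimethylpropanamide | CON(C)C(=O)C(C)(C)CI | intermediate
5 | bromomagnesium alkoxide of the tetrahedral adduct of 4 and EtMgBr | CCC(O[Mg]Br)(N(C)OC)C(C)(C)CI | intermediate
6 | 1-iodo-2,2-dimethylpentan-3-one | CCC(=O)C(C)(C)CI | intermediate
7 | (E)-but-2-enal | C/C=C/C=O | starting material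
8 | (Z)-enol bis[(−)-isopinocampheyl]borinate of 6 | C/C=C(\OB([C@@H]1C[C@@H]2C[C@H]([C@H]1C)C2(C)C)[C@@H]1C[C@@H]2C[C@H]([C@H]1C)C2(C)C)C(C)(C)CI | intermediate
9 | bis[(−)-isopinocampheyl]boron aldolate of 10 | C/C=C/[C@@H](OB([C@@H]1C[C@@H]2C[C@H]([C@H]1C)C2(C)C)[C@@H]1C[C@@H]2C[C@H]([C@H]1C)C2(C)C)[C@H](C)C(=O)C(C)(C)CI | intermediate
10 | (4S,5R,6E)-5-hydroxy-1-iodo-2,2,4-trimethyloct-6-en-3-one | C/C=C/[C@@H](O)[C@H](C)C(=O)C(C)(C)CI | intermediate
11 | (4S,5R,6E)-5-(tert-butyldimethylsilyloxy)-1-iodo-2,2,4-trimethyloct-6-en-3-one | C/C=C/[C@@H](O[Si](C)(C)C(C)(C)C)[C@H](C)C(=O)C(C)(C)CI | intermediate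
12 | secondary ozonide (3-methyl-1,2,4-trioxolan-5-yl compound) of 11 | CC1OOC(O1)[C@@H](O[Si](C)(C)C(C)(C)C)[C@H](C)C(=O)C(C)(C)CI | intermediate
13 | (2S,3S)-2-(tert-butyldimethylsilyloxy)-6-iodo-3,5,5-trimethyl-4-oxohexanal | O=C[C@@H](O[Si](C)(C)C(C)(C)C)[C@H](C)C(=O)C(C)(C)CI | intermediate
14 | open zinc homoenolate (iodozinc at C2 of 13) | O=C[C@@H](O[Si](C)(C)C(C)(C)C)[C@H](C)C(=O)C(C)(C)C[Zn]I | intermediate
15 | iodozinc 2,2-dimethylcyclopropan-1-olate (both epimers at the carbinol carbon) | O=C[C@@H](O[Si](C)(C)C(C)(C)C)[C@H](C)C1(O[Zn]I)CC1(C)C | intermediate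
16 | (4S,5S,6S)-5-(tert-butyldimethylsilyloxy)-4-hydroxy-2,2,6-trimethylcyclohexan-1-one | O=C1[C@@H](C)[C@H](O[Si](C)(C)C(C)(C)C)[C@@H](O)CC1(C)C | intermediate
17 | (4S,5S,6S)-4,5-bis(tert-butyldimethylsilyloxy)-2,2,6-trimethylcyclohexan-1-one | O=C1[C@@H](C)[C@H](O[Si](C)(C)C(C)(C)C)[C@@H](O[Si](C)(C)C(C)(C)C)CC1(C)C | intermediate
18 | potassium enolate of 17 | CC1=C(O[K])C(C)(C)C[C@H](O[Si](C)(C)C(C)(C)C)[C@H]1O[Si](C)(C)C(C)(C)C | intermediate
19 | (3S,4S)-3,4-bis(tert-butyldimethylsilyloxy)-2,6,6-trimethylcyclohex-1-en-1-yl trifluoromethanesulfonate | CC1=C(OS(=O)(=O)C(F)(F)F)C(C)(C)C[C@H](O[Si](C)(C)C(C)(C)C)[C@H]1O[Si](C)(C)C(C)(C)C | intermediate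
20 | (2E)-3-methylpent-2-en-4-yn-1-ol | C#C/C(C)=C/CO | starting material
21 | (2E)-5-[(3S,4S)-3,4-bis(tert-butyldimethylsilyloxy)-2,6,6-trimethylcyclohex-1-en-1-yl]-3-methylpent-2-en-4-yn-1-ol | CC1=C(C#C/C(C)=C/CO)C(C)(C)C[C@H](O[Si](C)(C)C(C)(C)C)[C@H]1O[Si](C)(C)C(C)(C)C | intermediate
22 | (3S,4S)-1-[(3E)-5-bromo-3-methylpent-3-en-1-yn-1-yl]-3,4-bis(tert-butyldimethylsilyloxy)-2,6,6-trimethylcyclohex-1-ene | CC1=C(C#C/C(C)=C/CBr)C(C)(C)C[C@H](O[Si](C)(C)C(C)(C)C)[C@H]1O[Si](C)(C)C(C)(C)C | intermediate
23 | tributyl{(2E)-5-[(3S,4S)-3,4-bis(tert-butyldimethylsilyloxy)-2,6,6-trimethylcyclohex-1-en-1-yl]-3-methylpent-2-en-4-yn-1-yl}phosphonium bromide | CC1=C(C#C/C(C)=C/C[P+](CCCC)(CCCC)CCCC)C(C)(C)C[C@H](O[Si](C)(C)C(C)(C)C)[C@H]1O[Si](C)(C)C(C)(C)C.[Br-] | intermediate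
24 | (2E,4E,6E)-2,7-dimethylocta-2,4,6-trienedial | O=C/C(C)=C/C=C/C=C(C)/C=O | starting material
25 | tributylphosphonium ylide of 23 | CC1=C(C#C/C(C)=C/C=P(CCCC)(CCCC)CCCC)C(C)(C)C[C@H](O[Si](C)(C)C(C)(C)C)[C@H]1O[Si](C)(C)C(C)(C)C | intermediate
26 | all-E C25 monoaldehyde (product of the first olefination) | CC1=C(C#C/C(C)=C/C=C/C(C)=C/C=C/C=C(C)/C=O)C(C)(C)C[C@H](O[Si](C)(C)C(C)(C)C)[C@H]1O[Si](C)(C)C(C)(C)C | intermediate
27 | (all-E,3S,4S,3'S,4'S)-3,4,3',4'-tetrakis(tert-butyldimethylsilyloxy)-7,8,7',8'-tetradehydro-β,β-carotene | CC1=C(C#C/C(C)=C/C=C/C(C)=C/C=C/C=C(C)/C=C/C=C(\C)C#CC2=C(C)[C@H](O[Si](C)(C)C(C)(C)C)[C@@H](O[Si](C)(C)C(C)(C)C)CC2(C)C)C(C)(C)C[C@H](O[Si](C)(C)C(C)(C)C)[C@H]1O[Si](C)(C)C(C)(C)C | intermediate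
28 | (all-E,3S,4S,3'S,4'S)-7,8,7',8'-tetradehydro-β,β-carotene-3,4,3',4'-tetrol | CC1=C(C#C/C(C)=C/C=C/C(C)=C/C=C/C=C(C)/C=C/C=C(\C)C#CC2=C(C)[C@H](O)[C@@H](O)CC2(C)C)C(C)(C)C[C@H](O)[C@H]1O | target

**Step count and risks**

Total step count: 14. Longest linear sequence: 14 steps (1 → 28); 7, 20 and 24 enter as purchased building blocks.

Steps most likely to fail:

Step 7 (proposed new method). The organozinc may stay parked as the cyclopropoxide or be protonated before it reaches the aldehyde, or the aldehyde face may be chosen poorly. The fallback uses known chemistry and gives up the homoenolate manifold for a carbonyl-selective alkylchromium nucleophile. It sets out from 13, which is treated with CrCl2 and catalytic cobalt phthalocyanine (CoPc, C32H16CoN8) in DMF at 25 °C (cobalt-catalysed alkyl Nozaki–Hiyama–Kishi cyclization). The trivalent alkylchromium species adds to aldehydes but not to ketones, so no cyclopropoxide can form, and the same all-equatorial chair should deliver 16, where the route is rejoined. No new compound is made on the way.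

Step 4. Enolization of the hindered ketone by the bulky boron triflate may be slow, and facial discrimination may be insufficient or opposite to the assumed sense.

Step 13. The ylide is delocalized over C11–C9, which may scramble the 9E geometry, and E selectivity at C11=C12 may be incomplete; equilibration afterwards is not an option because it would also move C9. The fallback reverses the polarity so that no carbanion is conjugated with C9=C10. It sets out from 21 and 24. Oxidation of 21 with MnO2 (CH2Cl2, 25 °C) should give the C15 enal (2E)-5-[(3S,4S)-3,4-bis(tert-butyldimethylsilyloxy)-2,6,6-trimethylcyclohex-1-en-1-yl]-3-methylpent-2-en-4-ynal F1. Reduction of 24 with NaBH4 (MeOH, 0 °C) should give (2E,4E,6E)-2,7-dimethylocta-2,4,6-triene-1,8-diol F2, which PBr3 (Et2O, pyridine, −10 °C) should convert into (2E,4E,6E)-1,8-dibromo-2,7-dimethylocta-2,4,6-triene F3 and P(OEt)3 (neat, 110 °C, Arbuzov reaction) into tetraethyl [(2E,4E,6E)-2,7-dimethylocta-2,4,6-triene-1,8-diyl]bis(phosphonate) F4. Double Horner–Wadsworth–Emmons olefination of F4 with two equivalents of F1 (NaH, THF, 0 °C) should give 27, where the route is rejoined.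

**Further compounds**

F0 | step 7 | none | none
F1 | step 13 | (2E)-5-[(3S,4S)-3,4-bis(tert-butyldimethylsilyloxy)-2,6,6-trimethylcyclohex-1-en-1-yl]-3-methylpent-2-en-4-ynal | CC1=C(C#C/C(C)=C/C=O)C(C)(C)C[C@H](O[Si](C)(C)C(C)(C)C)[C@H]1O[Si](C)(C)C(C)(C)C
F2 | step 13 | (2E,4E,6E)-2,7-dimethylocta-2,4,6-triene-1,8-diol | OC/C(C)=C/C=C/C=C(C)/CO
F3 | step 13 | (2E,4E,6E)-1,8-dibromo-2,7-dimethylocta-2,4,6-triene | BrC/C(C)=C/C=C/C=C(C)/CBr
F4 | step 13 | tetraethyl [(2E,4E,6E)-2,7-dimethylocta-2,4,6-triene-1,8-diyl]bis(phosphonate) | CCOP(=O)(OCC)C/C(C)=C/C=C/C=C(C)/CP(=O)(OCC)OCC
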